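Germacrane numbering is used. The O–C12(=O) unit of the α-methylene-γ-lactone ring is taken as one molecule of CO2, stitched between C11 and C8. The key step exploits the C8(O)–C9=C10–C1(OH) array of the ten-membered ring, which is the 1,4-opened form of a C1–C10 vinyl epoxide. Its precursor is a cyclodecene with a C11 alkenylboronate, a Z-C8=C9 olefin and a trans-C1,C10-epoxide. Copper-catalysed carboxylation makes the acrylate. Its oxygen closes the lactone on a π-allylpalladium, setting C8, the Z-C9=C10 olefin and the free C1 alcohol at once. The ring comes from metathesis, C6/C7 from an Evans aldol, both epoxides from neryl acetate.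

Key step: step 14

Assumption: neryl acetate, buta-2,3-dienoic acid, (S)-4-benzyloxazolidin-2-one and angelic acid are taken as commercial. Bpin = 4,4,5,5-tetramethyl-1,3,2-dioxaborolan-2-yl. IPr = 1,3-bis(2,6-diisopropylphenyl)imidazol-2-ylidene.

Step 1
Reactants: 1 neryl acetate
Product: 2 (2Z,6E)-8-hydroxy-3,7-dimethylocta-2,6-dien-1-yl acetate
Conditions: SeO2 (cat.), t-BuOOH, salicylic acid (cat.), CH2Cl2, 0 °C to rt
Reagents that add atoms: tert-butyl hydroperoxide, CC(C)(C)OO
Why: Allylic oxidation with SeO2 (ene reaction, then [2,3]-sigmatropic shift) attacks the more electron-rich distal olefin and, as usual for gem-dimethyl olefins, only its E-methyl group, which becomes C9.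

Step 2
Reactants: 2 (2Z,6E)-8-hydroxy-3,7-dimethylocta-2,6-dien-1-yl acetate
Product: 3 (2Z)-5-[(2R,3R)-3-(hydroxymethyl)-3-methyloxiran-2-yl]-3-methylpent-2-en-1-yl acetate
Conditions: Ti(OiPr)4 (cat.), D-(−)-diisopropyl tartrate (cat.), t-BuOOH, 4 Å MS, CH2Cl2, −20 °C
Reagents that add atoms: tert-butyl hydroperoxide, CC(C)(C)OO
Why: Sharpless asymmetric epoxidation touches only the olefin with a free allylic hydroxyl, and the D-(−)-tartrate ligand sets the (1R,10R)-trans-epoxide from the E-olefin.

Step 3
Reactants: 3 epoxy alcohol acetate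
Product: 4 (2Z)-5-[(2R,3R)-3-(hydroxymethyl)-3-methyloxiran-2-yl]-3-methylpent-2-en-1-ol
Conditions: K2CO3 (cat.), MeOH, 0 °C
Reagents that add atoms: none
Why: Base-catalysed transesterification removes the acetate under conditions too mild for a Payne rearrangement and uncovers the second allylic alcohol.

Step 4
Reactants: 4 epoxy allylic diol
Product: 5 bis-epoxy diol {(2R,3R)-3-[2-((2R,3S)-3-(hydroxymethyl)-2-methyloxiran-2-yl)ethyl]-2-methyloxiran-2-yl}methanol
Conditions: Ti(OiPr)4 (cat.), L-(+)-diisopropyl tartrate (cat.), t-BuOOH, 4 Å MS, CH2Cl2, −20 °C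
Reagents that add atoms: tert-butyl hydroperoxide, CC(C)(C)OO
Why: A second Sharpless asymmetric epoxidation, now with the L-(+)-tartrate, sets the (4R,5S)-cis-epoxide from the Z-olefin, and any minor enantiomer carried from step 2 ends up as a separable diastereomer.

Step 5
Reactants: 5 bis-epoxy diol
Product: 6 bis-epoxy dialdehyde (2S,3R)-3-{2-[(2R,3R)-3-formyl-2-methyloxiran-2-yl]ethyl}-2-methyloxirane-2-carbaldehyde (same spatial arrangement as 5, descriptors change by priority only)
Conditions: Dess–Martin periodinane, pyridine, CH2Cl2, 0 °C to rt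
Reagents that add atoms: none
Why: Dess–Martin oxidation takes both primary epoxy alcohols (C6 and C9) to the aldehydes without touching the epoxides, with pyridine buffering the acetic acid.

Step 6
Reactants: 7 buta-2,3-dienoic acid; 8 (S)-4-benzyloxazolidin-2-one
Product: 10 (S)-4-benzyl-3-(buta-2,3-dienoyl)oxazolidin-2-one, via mixed pivalic anhydride 9 (not isolated)
Conditions: t-BuCOCl, Et3N, THF, −20 °C; then LiCl, 8, −20 °C to rt
Reagents that add atoms: none
Why: N-Acylation of the oxazolidinone through the mixed pivalic anhydride with LiCl activation avoids the strong base that the allenoyl group would not tolerate.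

Step 7
Reactants: 10 N-allenoyl oxazolidinone
Product: 11 (S)-4-benzyl-3-[3-(Bpin)but-3-enoyl]oxazolidin-2-one
Conditions: CuCl (cat.), Xantphos (cat.), NaOtBu (cat.), B2pin2, MeOH, THF, 0 °C
Reagents that add atoms: bis(pinacolato)diboron, CC1(C)OB(OC1(C)C)B1OC(C)(C)C(C)(C)O1
Why: Copper-catalysed conjugate borylation of an allenoyl acceptor puts boron on the central allene carbon, and α-protonation of the copper enolate leaves the β,γ-unsaturated 1,1-disubstituted alkenylboronate (C11, C13).

Step 8
Reactants: 11 boryl butenoyl oxazolidinone; 6 bis-epoxy dialdehyde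
Product: 13 Evans syn-aldol adduct (6S carbinol; 7S carbon bearing the 1-(Bpin)vinyl group and the imide carbonyl C8; C9 aldehyde intact), via boron Z-enolate 12 (not isolated)
Conditions: Bu2BOTf, Et3N, CH2Cl2, −78 to 0 °C; then 6 (slight excess), −78 °C; pH 7 buffer/MeOH work-up without peroxide
Reagents that add atoms: none
Why: In this Evans syn-aldol reaction the Z-boron enolate reacts through a Zimmerman–Traxler chair on the face left open by the benzyl group, which sets C6 and C7 (matched with the polar Felkin–Anh preference of the epoxy aldehyde for the 5,6-anti product), and the compact transition state should favour the C6 aldehyde (tertiary α-carbon) over the C9 aldehyde (quaternary α-carbon).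

Step 9
Reactants: 13 aldol adduct
Product: 14 triol (C8 and C9 primary alcohols, C6 secondary alcohol, both epoxides, 1-(Bpin)vinyl on C7, configuration unchanged)
Conditions: LiBH4, MeOH (1 equiv), THF, 0 °C
Reagents that add atoms: none
Why: Reductive cleavage of the N-acyl oxazolidinone with LiBH4 gives the C8 alcohol and reduces the C9 aldehyde at the same time, leaving the epoxides, the boronate and all stereocentres untouched.

Step 10
Reactants: 14 triol
Product: 15 hydroxy dialdehyde (C8 and C9 aldehydes, free C6 alcohol)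
Conditions: TEMPO (cat.), PhI(OAc)2, CH2Cl2, rt
Reagents that add atoms: none
Why: Oxoammonium (TEMPO) oxidation is selective for primary over secondary alcohols, so C8 and C9 become aldehydes while the hindered C6 carbinol stays free.

Step 11
Reactants: 15 hydroxy dialdehyde
Product: 16 diene alcohol (vinyl on C7, vinyl on the C10 epoxide carbon, free C6 alcohol)
Conditions: RhCl(PPh3)3 (cat.), PPh3, TMSCHN2, i-PrOH, THF, rt
Reagents that add atoms: (trimethylsilyl)diazomethane, C[Si](C)(C)C=[N+]=[N-]
Why: Rhodium-catalysed methylenation releases Ph3P=CH2 slowly under neutral, salt-free conditions (Wittig reaction), so both aldehydes are converted without retro-aldol cleavage, dehydration or epimerisation at C7.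

Step 12
Reactants: 16 diene alcohol; 17 angelic acid
Product: 19 C6 angelate of 16, via Yamaguchi mixed anhydride 18 (not isolated)
Conditions: 2,4,6-trichlorobenzoyl chloride, Et3N, toluene, rt; then 16, 80 °C
Reagents that add atoms: none
Why: Yamaguchi esterification without DMAP acylates the hindered C6 alcohol with retention at C6 and keeps the Z geometry of the angelate, while excess Et3N protects the acid-labile vinyl epoxide.

Step 13
Reactants: 19 acyclic diene angelate
Product: 20 cyclodecene (Z-C8=C9 olefin, (1R,10R)-trans-epoxide, (4R,5S)-cis-epoxide, 6S angelate, 1-(Bpin)vinyl on C7)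
Conditions: second-generation Grubbs catalyst RuCl2(=CHPh)(PCy3)(SIMes) (cat.), 1,4-benzoquinone (cat.), toluene, high dilution, 80 °C
Reagents that add atoms: none
Why: Ring-closing metathesis engages only the two monosubstituted vinyl groups (the 1,1-disubstituted alkenylboronate and the trisubstituted angelate are inert), and the strain of an E-olefin next to the trans-epoxide in a ten-membered ring should direct closure to the Z-olefin.

Step 14
Reactants: 20 cyclodecene boronate
Product: 22 target, (1R,4R,5S,6S,7R,8S,9Z)-6-angeloyloxy-4,5-epoxy-1-hydroxygermacra-9,11(13)-dien-12,8-olide, via potassium acrylate 21 (not isolated)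
Conditions: (IPr)CuCl (cat.), KOtBu (1.05 equiv), Pd(PPh3)4 (cat.), CO2 (1 atm), THF (dilute), 60 °C; aqueous work-up
Reagents that add atoms: carbon dioxide, O=C=O
Why: Proposed new method: KOtBu turns the C11 boronate into its ate complex, (IPr)Cu–OtBu takes over the alkenyl group and the alkenylcopper inserts CO2 (C11–C12 bond) to give acrylate 21, while zerovalent palladium ionises only the allylic C10–O bond of the vinyl epoxide, anti to oxygen, to an anti,anti-π-allylpalladium alkoxide that the CO2 atmosphere buffers as its hemicarbonate. The carboxylate oxygen then attacks C8 on the face opposite palladium (O–C8 bond), a 5-exo closure of the γ-lactone on the allyl terminus, and work-up frees the C1 alcohol. The closest known reaction types are the copper–NHC-catalysed carboxylation of alkenylboronic esters, the palladium-catalysed syn-1,4-addition of carboxylates to diene monoepoxides, and the carboxylative coupling of organometallics, CO2 and allyl halides to allyl esters; their merger on one substrate is what is new. C8 is the only new stereocentre: double inversion places its oxygen on the allyl face that the epoxide oxygen left, which for the (1R,10R)-trans-epoxide and the Z-C8=C9 olefin means 8S and hence the trans-fused lactone, while C1 keeps its C–O bond and the ring-enforced anti position of C1 on the allyl unit gives the Z-C9=C10 olefin. The step needs chemoselectivity between the two epoxides (the C4–C5 epoxide is not allylic and is not ionised), regioselectivity for C8 over C10 (five- against seven-membered ring, secondary against fully substituted terminus), and survival of the angelate and the new methylene lactone (the base is consumed as the borate and no free alkoxide persists under CO2).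

Compound list
1 | neryl acetate, (2Z)-3,7-dimethylocta-2,6-dien-1-yl acetate | CC(C)=CCC/C(C)=C\COC(C)=O | starting material
2 | (2Z,6E)-8-hydroxy-3,7-dimethylocta-2,6-dien-1-yl acetate | OC/C(C)=C/CC/C(C)=C\COC(C)=O | intermediate
3 | (2Z)-5-[(2R,3R)-3-(hydroxymethyl)-3-methyloxiran-2-yl]-3-methylpent-2-en-1-yl acetate | OC[C@@]1(C)O[C@@H]1CC/C(C)=C\COC(C)=O | intermediate
4 | (2Z)-5-[(2R,3R)-3-(hydroxymethyl)-3-methyloxiran-2-yl]-3-methylpent-2-en-1-ol | OC[C@@]1(C)O[C@@H]1CC/C(C)=C\CO | intermediate
5 | bis-epoxy diol (1R,10R trans-epoxide; 4R,5S cis-epoxide) | OC[C@@]1(C)O[C@@H]1CC[C@@]2(C)O[C@H]2CO | intermediate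
6 | bis-epoxy dialdehyde (C6 and C9 aldehydes) | O=C[C@@]1(C)O[C@@H]1CC[C@@]2(C)O[C@H]2C=O | intermediate
7 | buta-2,3-dienoic acid | C=C=CC(=O)O | starting material
8 | (S)-4-benzyloxazolidin-2-one | O=C1N[C@@H](Cc2ccccc2)CO1 | starting material
9 | buta-2,3-dienoic pivalic anhydride | C=C=CC(=O)OC(=O)C(C)(C)C | intermediate
10 | (S)-4-benzyl-3-(buta-2,3-dienoyl)oxazolidin-2-one | C=C=CC(=O)N1[C@@H](Cc2ccccc2)COC1=O | intermediate
11 | (S)-4-benzyl-3-[3-(Bpin)but-3-enoyl]oxazolidin-2-one | C=C(B1OC(C)(C)C(C)(C)O1)CC(=O)N1[C@@H](Cc2ccccc2)COC1=O | intermediate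
12 | dibutylboron Z-enolate of 11 | C=C(B1OC(C)(C)C(C)(C)O1)/C=C(\OB(CCCC)CCCC)N1[C@@H](Cc2ccccc2)COC1=O | intermediate
13 | Evans syn-aldol adduct (6S,7S; C9 aldehyde intact) | O=C[C@@]1(C)O[C@@H]1CC[C@@]2(C)O[C@H]2[C@@H](O)[C@H](C(=C)B3OC(C)(C)C(C)(C)O3)C(=O)N4[C@@H](Cc5ccccc5)COC4=O | intermediate
14 | triol (C6, C8, C9 hydroxyls) | OC[C@@]1(C)O[C@@H]1CC[C@@]2(C)O[C@H]2[C@@H](O)[C@H](C(=C)B3OC(C)(C)C(C)(C)O3)CO | intermediate
15 | hydroxy dialdehyde (C8 and C9 aldehydes) | O=C[C@@]1(C)O[C@@H]1CC[C@@]2(C)O[C@H]2[C@@H](O)[C@H](C(=C)B3OC(C)(C)C(C)(C)O3)C=O | intermediate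
16 | diene alcohol | C=C[C@@]1(C)O[C@@H]1CC[C@@]2(C)O[C@H]2[C@@H](O)[C@H](C(=C)B3OC(C)(C)C(C)(C)O3)C=C | intermediate
17 | angelic acid, (Z)-2-methylbut-2-enoic acid | C/C=C(/C)C(=O)O | starting material
18 | angelic 2,4,6-trichlorobenzoic anhydride | C/C=C(/C)C(=O)OC(=O)c1c(Cl)cc(Cl)cc1Cl | intermediate
19 | acyclic diene angelate | C=C[C@@]1(C)O[C@@H]1CC[C@@]2(C)O[C@H]2[C@@H](OC(=O)/C(C)=C\C)[C@H](C(=C)B3OC(C)(C)C(C)(C)O3)C=C | intermediate
20 | cyclodecene boronate (Z-C8=C9, vinyl epoxide) | C=C(B4OC(C)(C)C(C)(C)O4)[C@@H]1/C=C\[C@@]2(C)O[C@@H]2CC[C@@]3(C)O[C@H]3[C@H]1OC(=O)/C(C)=C\C | intermediate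
21 | potassium 2-substituted acrylate | C=C(C(=O)[O-])[C@@H]1/C=C\[C@@]2(C)O[C@@H]2CC[C@@]3(C)O[C@H]3[C@H]1OC(=O)/C(C)=C\C.[K+] | intermediate
22 | CNP0191628.1 | C=C1C(=O)O[C@H]2/C=C(/C)[C@H](O)CC[C@@]3(C)O[C@H]3[C@@H](OC(=O)/C(C)=C\C)[C@H]12 | target

Total step count: 14. Longest linear sequence: 12 steps (steps 1–5 and 8–14, from neryl acetate).

Steps most likely to fail

Step 14. Protodeboronation or allyl–alkenyl cross-coupling may outrun CO2 insertion. The two catalysts may interfere with each other. Slow lactone closure may let the π-allyl intermediate rest as the cyclic carbonate or lose its geometry. The fallback sets out from 20 and separates the two bond formations into two established reactions. Copper–NHC-catalysed carboxylation of the boronate alone ((IPr)CuCl, KOtBu, CO2, THF), followed by mild acidification, gives the isolated acrylic acid F1. This acid is then cyclised with Pd(PPh3)4 in THF at rt under neutral conditions, where it acts as pronucleophile and proton source for the alkoxide (carboxylic acid 1,4-addition to a vinyl epoxide). The fallback comes back to the route at 22.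

Step 13. Oligomerisation may replace closure of the strained ring. Initiation at the vinyl group on the fully substituted C10 may be sluggish. Closure may also drift towards the E-olefin, which would lead to the wrong C8 configuration later. The fallback replaces metathesis by an intramolecular Wittig reaction of a non-stabilised ylide, which is Z-selective by its own mechanism, and sets out from triol 14. Appel iodination (I2, PPh3, imidazole) should convert only the C8 alcohol, since displacement at the neopentyl-type C9 and at the hindered C6 is slow, and gives the primary iodide F2. TEMPO/PhI(OAc)2 oxidises the remaining primary alcohol to the iodo epoxy aldehyde F3. Yamaguchi esterification with 17 gives the iodo aldehyde angelate F4. PPh3 in MeCN at 70 °C gives the phosphonium iodide F5. Slow addition of F5 to KHMDS in THF at high dilution closes the ring and comes back to the route at 20.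

Step 8. Discrimination between the two aldehyde groups may be poor, giving addition at C9 or double addition. The fallback masks C9 as a silyl ether and sets out from epoxy alcohol 3. TBSCl/imidazole gives the silyl ether acetate F6. K2CO3/MeOH gives the allylic alcohol F7. Sharpless epoxidation with the L-(+)-tartrate gives the bis-epoxy alcohol F8. Dess–Martin oxidation gives the monoaldehyde F9. The same Evans aldol reaction with 11 gives the silylated aldol adduct F10. LiBH4 gives the silylated diol F11. Et3N·3HF in THF removes the silyl group and comes back to the route at 14.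

Further compounds
F1 | step 14 | 2-substituted acrylic acid (free acid of 21) | C=C(C(=O)O)[C@@H]1/C=C\[C@@]2(C)O[C@@H]2CC[C@@]3(C)O[C@H]3[C@H]1OC(=O)/C(C)=C\C
F2 | step 13 | C8 primary iodide with free C6 and C9 alcohols | OC[C@@]1(C)O[C@@H]1CC[C@@]2(C)O[C@H]2[C@@H](O)[C@H](C(=C)B3OC(C)(C)C(C)(C)O3)CI
F3 | step 13 | iodo epoxy aldehyde (C9 aldehyde, free C6 alcohol) | O=C[C@@]1(C)O[C@@H]1CC[C@@]2(C)O[C@H]2[C@@H](O)[C@H](C(=C)B3OC(C)(C)C(C)(C)O3)CI
F4 | step 13 | iodo aldehyde angelate | O=C[C@@]1(C)O[C@@H]1CC[C@@]2(C)O[C@H]2[C@@H](OC(=O)/C(C)=C\C)[C@H](C(=C)B3OC(C)(C)C(C)(C)O3)CI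
F5 | step 13 | C8 triphenylphosphonium iodide | O=C[C@@]1(C)O[C@@H]1CC[C@@]2(C)O[C@H]2[C@@H](OC(=O)/C(C)=C\C)[C@H](C(=C)B3OC(C)(C)C(C)(C)O3)C[P+](c4ccccc4)(c5ccccc5)c6ccccc6.[I-]
F6 | step 8 | C9 TBS ether of 3 | CC(C)(C)[Si](C)(C)OC[C@@]1(C)O[C@@H]1CC/C(C)=C\COC(C)=O
F7 | step 8 | C9 TBS ether allylic alcohol | CC(C)(C)[Si](C)(C)OC[C@@]1(C)O[C@@H]1CC/C(C)=C\CO
F8 | step 8 | C9 TBS ether bis-epoxy alcohol | CC(C)(C)[Si](C)(C)OC[C@@]1(C)O[C@@H]1CC[C@@]2(C)O[C@H]2CO
F9 | step 8 | C9 TBS ether C6 monoaldehyde | CC(C)(C)[Si](C)(C)OC[C@@]1(C)O[C@@H]1CC[C@@]2(C)O[C@H]2C=O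
F10 | step 8 | silylated Evans syn-aldol adduct | CC(C)(C)[Si](C)(C)OC[C@@]1(C)O[C@@H]1CC[C@@]2(C)O[C@H]2[C@@H](O)[C@H](C(=C)B3OC(C)(C)C(C)(C)O3)C(=O)N4[C@@H](Cc5ccccc5)COC4=O
F11 | step 8 | silylated C6,C8 diol | CC(C)(C)[Si](C)(C)OC[C@@]1(C)O[C@@H]1CC[C@@]2(C)O[C@H]2[C@@H](O)[C@H](C(=C)B3OC(C)(C)C(C)(C)O3)CO
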